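**Retrosynthetic overview**

- Ring numbering: C1 (methyl-bearing alkene carbon), C2 (alkene CH), C3 (CH2), C4 (isovalerate carbinol), C5 (CMe2), C6 (CH carrying C7H2–O–coumarin). The plan rests on one feature: the C4 oxygen is β to C2, so with a ketone at C2 the bond C3–C4 is an aldol bond, and because C5 is quaternary a C4 aldehyde cannot enolise and can only be the acceptor.
- Backwards: C7–O aryl ether (Mitsunobu with umbelliferone); C1=C2 alkene from the C2 ketone via its enol triflate; C4 ester; then the only ring-forming event, the amine-catalysed aldol C3–C4 of an acyclic 5-oxohexanal.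
- The keto aldehyde comes from one ozonolysis of a diene (vinyl gives the C4 aldehyde, the 2-butenyl unit gives the C2 methyl ketone). The diene comes from an Ireland–Claisen rearrangement that forms C6–C1 and sets C6 and C1 by chirality transfer from (R,E)-3-methylpent-3-en-2-ol.
- C1 is erased at the enol triflate, but it is built as the epimer with methyl cis to C7, because that epimer steers the chair of the aldol.

Key step: step 7

Remark on the chemistry: in an acid-bridged enamine aldol of this closure type the new C4–O bond is axial on the forming chair, so it is cis to C7 only if C7 is axial too; the keto aldehyde is therefore made with the C1 methyl cis to C7 (4R in the hexanal numbering), and a primary amino acid is used as the amine.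

**Route**

Step 1
Reactants: 1 (E)-3-methylpent-3-en-2-one
Product: 2 (2R,3E)-3-methylpent-3-en-2-ol
Conditions: (S)-2-methyl-CBS-oxazaborolidine (10 mol%), catecholborane, toluene, −78 °C; aq. NaOH work-up
Reagents that add atoms: none
Why: Corey–Bakshi–Shibata reduction, in which the ketone binds the oxazaborolidine boron anti to the larger 2-butenyl group, so hydride should be delivered to the face that gives the (R)-carbinol, with 1,2-selectivity at low temperature.

Step 2
Reactants: 2 (2R,3E)-3-methylpent-3-en-2-ol; 3 3,3-dimethylpent-4-enoic acid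
Product: 4 (2R,3E)-3-methylpent-3-en-2-yl 3,3-dimethylpent-4-enoate
Conditions: DCC, DMAP (cat.), CH2Cl2, 0 °C → rt
Reagents that add atoms: none
Why: Steglich esterification through the O-acylisourea and the acylpyridinium ion, which does not touch the carbinol stereocentre.

Step 3
Reactants: 4 (2R,3E)-3-methylpent-3-en-2-yl 3,3-dimethylpent-4-enoate
Product: 6 trimethylsilyl (2S,3R,4E)-3,4-dimethyl-2-(2-methylbut-3-en-2-yl)hex-4-enoate, via silyl ketene acetal 5 (not isolated)
Conditions: LiN(iPr)2, THF–DMPU, −78 °C; Me3SiCl; −78 °C → 60 °C; volatiles removed, crude 6 used directly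
Reagents that add atoms: chlorotrimethylsilane, C[Si](C)(C)Cl
Why: Ireland–Claisen rearrangement, in which enolisation in the presence of DMPU should give the (Z)-ketene acetal 5 (tert-alkyl residue cis to OSiMe3) and the [3,3] shift through a chair with the carbinol methyl and the tert-alkyl residue equatorial forms C6–C1, transfers the carbinol chirality to ring C6 (S, ester C2) and ring C1 (R, ester C3), and leaves an (E)-alkene.

Step 4
Reactants: 6 trimethylsilyl (2S,3R,4E)-3,4-dimethyl-2-(2-methylbut-3-en-2-yl)hex-4-enoate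
Product: 7 (2S,3R,4E)-3,4-dimethyl-2-(2-methylbut-3-en-2-yl)hex-4-en-1-ol
Conditions: LiAlH4, THF, 0 °C → reflux; aq. NaOH work-up
Reagents that add atoms: none
Why: Hydride reduction of the silyl ester to the primary alcohol (C7), under which neither stereocentre is acidic.

Step 5
Reactants: 7 (2S,3R,4E)-3,4-dimethyl-2-(2-methylbut-3-en-2-yl)hex-4-en-1-ol
Product: 8 tert-butyl{[(2S,3R,4E)-3,4-dimethyl-2-(2-methylbut-3-en-2-yl)hex-4-en-1-yl]oxy}dimethylsilane
Conditions: TBSCl, imidazole, DMF, rt
Reagents that add atoms: tert-butyldimethylsilyl chloride, CC(C)(C)[Si](C)(C)Cl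
Why: Standard silylation of a primary alcohol through the N-silylimidazolium ion, giving an ether that survives ozone, amine catalysis, triflation and palladium.

Step 6
Reactants: 8 tert-butyl{[(2S,3R,4E)-3,4-dimethyl-2-(2-methylbut-3-en-2-yl)hex-4-en-1-yl]oxy}dimethylsilane
Product: 10 (3S,4R)-3-{[(tert-butyldimethylsilyl)oxy]methyl}-2,2,4-trimethyl-5-oxohexanal, via bis-ozonide 9 (not isolated)
Conditions: O3, CH2Cl2, −78 °C; then PPh3, −78 °C → rt
Reagents that add atoms: ozone, [O-][O+]=O
Why: Ozonolysis with reductive work-up cleaves both alkenes at once (vinyl to the C4 aldehyde, trisubstituted alkene to the C2 methyl ketone), and the neutral phosphine reduction should spare the C1 stereocentre next to the new ketone.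

Step 7
Reactants: 10 (3S,4R)-3-{[(tert-butyldimethylsilyl)oxy]methyl}-2,2,4-trimethyl-5-oxohexanal
Product: 11 (2R,3S,5R)-3-{[(tert-butyldimethylsilyl)oxy]methyl}-5-hydroxy-2,4,4-trimethylcyclohexan-1-one
Conditions: phenylalanine (30 mol%, whichever enantiomer is matched to 10), DMSO, H2O (5 equiv), rt
Reagents that add atoms: none
Why: Phenylalanine condenses with the methyl ketone to the terminal enamine (C2=C3), whose C3 adds to the C4 aldehyde while the carboxylic acid protonates the forming alkoxide, and hydrolysis of the iminium ion releases ketol 11 and the catalyst; the closest known reactions are amino-acid-catalysed aldol cyclisations of the Hajos–Parrish type and the amine-mediated closure of 2,2-disubstituted 5-oxohexanals. The six-membered ring closes in the 6-(enolendo)-exo-trig mode, because both enamine carbons C2 and C3 become ring members while the aldehyde C=O stays outside the ring. The new stereocentre C4 is controlled by the substrate chair and the acid bridge: the C1 methyl must be equatorial (axial it would be syn to the axial C5 methyl), which places the cis C6 side chain axial, and the hydrogen bond to the catalyst acid holds the aldehyde oxygen gauche to the enamine C–N bond, that is axial on the same face as C7, so C4 becomes R with oxygen cis to C7 as the target requires. A primary amino acid is chosen because its N–H can lie syn to the in-plane C1 methyl, where a pyrrolidine enamine would meet allylic 1,3-strain, and the matched enantiomer can reach the required face with its benzyl group turned away from the substrate. The step needs donor regioselectivity, secured because only the methyl-side enamine can close a six-membered ring and the aldehyde has no α-hydrogen next to quaternary C5, and it needs the ketol to survive without dehydration, which the neutral medium at room temperature should allow.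

Step 8
Reactants: 11 (2R,3S,5R)-3-{[(tert-butyldimethylsilyl)oxy]methyl}-5-hydroxy-2,4,4-trimethylcyclohexan-1-one
Product: 12 (1R,3S,4R)-3-{[(tert-butyldimethylsilyl)oxy]methyl}-2,2,4-trimethyl-5-oxocyclohexyl 3-methylbutanoate
Conditions: isovaleric anhydride, DMAP (cat.), pyridine, CH2Cl2, 0 °C → rt
Reagents that add atoms: 3-methylbutanoic anhydride, CC(C)CC(=O)OC(=O)CC(C)C
Why: DMAP-catalysed acylation through the acylpyridinium ion, run with a weak base at low temperature so that E1cB loss of the β-oxygen is avoided and C4 keeps its configuration.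

Step 9
Reactants: 12 (1R,3S,4R)-3-{[(tert-butyldimethylsilyl)oxy]methyl}-2,2,4-trimethyl-5-oxocyclohexyl 3-methylbutanoate
Product: 13 (1R,5R)-5-{[(tert-butyldimethylsilyl)oxy]methyl}-4,6,6-trimethyl-3-[(trifluoromethanesulfonyl)oxy]cyclohex-3-en-1-yl 3-methylbutanoate
Conditions: Tf2O, 2,6-di-tert-butyl-4-methylpyridine, CH2Cl2, 0 °C → rt
Reagents that add atoms: trifluoromethanesulfonic anhydride, O=S(=O)(OS(=O)(=O)C(F)(F)F)C(F)(F)F
Why: O-Triflation of the ketone followed by loss of the C1 proton to the hindered pyridine should favour the more substituted (C1=C2) enol triflate, which also erases the C1 stereocentre, and since no enolate is formed the β-ester at C4 should not eliminate.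

Step 10
Reactants: 13 (1R,5R)-5-{[(tert-butyldimethylsilyl)oxy]methyl}-4,6,6-trimethyl-3-[(trifluoromethanesulfonyl)oxy]cyclohex-3-en-1-yl 3-methylbutanoate
Product: 14 (1R,5S)-5-{[(tert-butyldimethylsilyl)oxy]methyl}-4,6,6-trimethylcyclohex-3-en-1-yl 3-methylbutanoate
Conditions: Pd(OAc)2 (5 mol%), PPh3, HCO2H, Bu3N, DMF, 60 °C
Reagents that add atoms: none
Why: Palladium-catalysed formate reduction of a vinyl triflate, in which oxidative addition to zerovalent palladium formed in situ, formate exchange, loss of CO2 and reductive elimination place hydrogen on C2 and fix the alkene between C1 and C2, with ester and silyl ether inert.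

Step 11
Reactants: 14 (1R,5S)-5-{[(tert-butyldimethylsilyl)oxy]methyl}-4,6,6-trimethylcyclohex-3-en-1-yl 3-methylbutanoate
Product: 15 (1R,5S)-5-(hydroxymethyl)-4,6,6-trimethylcyclohex-3-en-1-yl 3-methylbutanoate
Conditions: HF·pyridine, pyridine, THF, 0 °C → rt
Reagents that add atoms: none
Why: Fluoride cleavage of the primary silyl ether under buffered, slightly acidic conditions that should provoke neither ester cleavage nor acyl migration.

Step 12
Reactants: 15 (1R,5S)-5-(hydroxymethyl)-4,6,6-trimethylcyclohex-3-en-1-yl 3-methylbutanoate; 16 umbelliferone (7-hydroxy-2H-chromen-2-one)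
Product: 17 (1R,5S)-4,6,6-trimethyl-5-{[(2-oxo-2H-chromen-7-yl)oxy]methyl}cyclohex-3-en-1-yl 3-methylbutanoate
Conditions: PPh3, DIAD, THF, 0 °C → 40 °C
Reagents that add atoms: none
Why: Mitsunobu etherification, in which the primary alcohol is activated as the alkoxyphosphonium ion and displaced at C7 (not a stereocentre) by the acidic phenol.

**Compound list**

1 | (E)-3-methylpent-3-en-2-one | C/C=C(\C)C(C)=O | starting material
2 | (2R,3E)-3-methylpent-3-en-2-ol | C/C=C(\C)[C@@H](C)O | intermediate
3 | 3,3-dimethylpent-4-enoic acid | C=CC(C)(C)CC(=O)O | starting material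
4 | (2R,3E)-3-methylpent-3-en-2-yl 3,3-dimethylpent-4-enoate | C/C=C(\C)[C@@H](C)OC(=O)CC(C)(C)C=C | intermediate
5 | (Z)-trimethylsilyl ketene acetal of 4, trimethyl{[(1Z)-3,3-dimethyl-1-{[(2R,3E)-3-methylpent-3-en-2-yl]oxy}penta-1,4-dien-1-yl]oxy}silane | C/C=C(\C)[C@@H](C)O/C(O[Si](C)(C)C)=C/C(C)(C)C=C | intermediate
6 | trimethylsilyl (2S,3R,4E)-3,4-dimethyl-2-(2-methylbut-3-en-2-yl)hex-4-enoate | C/C=C(\C)[C@H](C)[C@H](C(=O)O[Si](C)(C)C)C(C)(C)C=C | intermediate
7 | (2S,3R,4E)-3,4-dimethyl-2-(2-methylbut-3-en-2-yl)hex-4-en-1-ol | C/C=C(\C)[C@H](C)[C@H](CO)C(C)(C)C=C | intermediate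
8 | tert-butyl{[(2S,3R,4E)-3,4-dimethyl-2-(2-methylbut-3-en-2-yl)hex-4-en-1-yl]oxy}dimethylsilane | C/C=C(\C)[C@H](C)[C@H](CO[Si](C)(C)C(C)(C)C)C(C)(C)C=C | intermediate
9 | bis-ozonide of 8 (both alkenes as 1,2,4-trioxolanes; mixture of isomers at the new ring carbons) | CC1OC(C)(OO1)[C@H](C)[C@H](CO[Si](C)(C)C(C)(C)C)C(C)(C)C1OCOO1 | intermediate
10 | (3S,4R)-3-{[(tert-butyldimethylsilyl)oxy]methyl}-2,2,4-trimethyl-5-oxohexanal | CC(=O)[C@H](C)[C@H](CO[Si](C)(C)C(C)(C)C)C(C)(C)C=O | intermediate
11 | (2R,3S,5R)-3-{[(tert-butyldimethylsilyl)oxy]methyl}-5-hydroxy-2,4,4-trimethylcyclohexan-1-one | C[C@H]1C(=O)C[C@@H](O)C(C)(C)[C@H]1CO[Si](C)(C)C(C)(C)C | intermediate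
12 | (1R,3S,4R)-3-{[(tert-butyldimethylsilyl)oxy]methyl}-2,2,4-trimethyl-5-oxocyclohexyl 3-methylbutanoate | C[C@H]1C(=O)C[C@@H](OC(=O)CC(C)C)C(C)(C)[C@H]1CO[Si](C)(C)C(C)(C)C | intermediate
13 | (1R,5R)-5-{[(tert-butyldimethylsilyl)oxy]methyl}-4,6,6-trimethyl-3-[(trifluoromethanesulfonyl)oxy]cyclohex-3-en-1-yl 3-methylbutanoate | CC1=C(OS(=O)(=O)C(F)(F)F)C[C@@H](OC(=O)CC(C)C)C(C)(C)[C@H]1CO[Si](C)(C)C(C)(C)C | intermediate
14 | (1R,5S)-5-{[(tert-butyldimethylsilyl)oxy]methyl}-4,6,6-trimethylcyclohex-3-en-1-yl 3-methylbutanoate | CC1=CC[C@@H](OC(=O)CC(C)C)C(C)(C)[C@H]1CO[Si](C)(C)C(C)(C)C | intermediate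
15 | (1R,5S)-5-(hydroxymethyl)-4,6,6-trimethylcyclohex-3-en-1-yl 3-methylbutanoate | CC1=CC[C@@H](OC(=O)CC(C)C)C(C)(C)[C@H]1CO | intermediate
16 | umbelliferone (7-hydroxy-2H-chromen-2-one) | O=c1ccc2ccc(O)cc2o1 | starting material
17 | (1R,5S)-4,6,6-trimethyl-5-{[(2-oxo-2H-chromen-7-yl)oxy]methyl}cyclohex-3-en-1-yl 3-methylbutanoate | CC1=CC[C@@H](OC(=O)CC(C)C)C(C)(C)[C@H]1COc1ccc2ccc(=O)oc2c1 | target

**Step count**

Total step count: 12. Longest linear sequence: 12 steps (1 → 17); acid 3 and umbelliferone 16 enter as purchased.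

**Steps most likely to fail**

Step 7. The closure may be slow enough for C1 to epimerise first, which would open the all-equatorial chair and lead to the C4 epimer; the ketol may also lose water to the enone. The fallback replaces the amine by a boron enolate, which keeps the closed transition state and the same chair argument. Keto aldehyde 10 is treated with Bu2BOTf and iPr2NEt in CH2Cl2 at −78 °C to give the methyl-side dibutylboron enolate F1. Boron then bridges the enolate and aldehyde oxygens, so closure on warming to 0 °C should again put the C4 oxygen axial and cis to C7 and give the boron aldolate F2. A pH 7 buffer/methanol work-up releases ketol 11, where the route is rejoined.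

Step 9. Proton loss may go toward C3 instead of C1, giving the regioisomeric enol triflate, or the ester carbonyl may take part at the activated ketone. The fallback fixes the regiochemistry under equilibrating conditions before the triflate is made. Ketone 12 is treated with Me3SiI and (Me3Si)2NH in CH2Cl2 (−20 °C → rt), which should give the more substituted trimethylsilyl enol ether F3. CsF and PhNTf2 in 1,2-dimethoxyethane then exchange silicon for the triflyl group at the same oxygen and return enol triflate 13.

Step 8. Acylation of the hindered axial hydroxyl may be slow, and base may then trigger β-elimination across C3–C4 in the β-hydroxy or β-acyloxy ketone. The fallback moves the esterification to the end, after the ketone is gone.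
- Ketol 11 is silylated with Et3SiOTf and 2,6-lutidine to the triethylsilyl ether F4.
- Tf2O with 2,6-di-tert-butyl-4-methylpyridine gives the enol triflate F5.
- Pd(OAc)2, PPh3, HCO2H and Bu3N reduce it to the alkene F6.
- HF·pyridine removes both silyl groups to give the diol F7.
- Mitsunobu reaction with 16 (PPh3, DIAD) should etherify only the primary hydroxyl, since the neopentyl secondary hydroxyl is inert, giving the hydroxy ether F8.
- Isovaleryl chloride, DMAP and pyridine acylate the homoallylic alcohol, which has no elimination pathway, and give target 17.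

**Further compounds**

F1 | step 7 | dibutylboron enolate of 10 at the methyl group, (3S,4R)-5-[(dibutylboranyl)oxy]-3-{[(tert-butyldimethylsilyl)oxy]methyl}-2,2,4-trimethylhex-5-enal | C=C(OB(CCCC)CCCC)[C@H](C)[C@H](CO[Si](C)(C)C(C)(C)C)C(C)(C)C=O
F2 | step 7 | O-dibutylboryl aldolate of ketol 11 | C[C@H]1C(=O)C[C@@H](OB(CCCC)CCCC)C(C)(C)[C@H]1CO[Si](C)(C)C(C)(C)C
F3 | step 9 | (1R,5R)-5-{[(tert-butyldimethylsilyl)oxy]methyl}-4,6,6-trimethyl-3-[(trimethylsilyl)oxy]cyclohex-3-en-1-yl 3-methylbutanoate | CC1=C(O[Si](C)(C)C)C[C@@H](OC(=O)CC(C)C)C(C)(C)[C@H]1CO[Si](C)(C)C(C)(C)C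
F4 | step 8 | (2R,3S,5R)-3-{[(tert-butyldimethylsilyl)oxy]methyl}-2,4,4-trimethyl-5-[(triethylsilyl)oxy]cyclohexan-1-one | C[C@H]1C(=O)C[C@@H](O[Si](CC)(CC)CC)C(C)(C)[C@H]1CO[Si](C)(C)C(C)(C)C
F5 | step 8 | (3R,5R)-3-{[(tert-butyldimethylsilyl)oxy]methyl}-2,4,4-trimethyl-5-[(triethylsilyl)oxy]cyclohex-1-en-1-yl trifluoromethanesulfonate | CC1=C(OS(=O)(=O)C(F)(F)F)C[C@@H](O[Si](CC)(CC)CC)C(C)(C)[C@H]1CO[Si](C)(C)C(C)(C)C
F6 | step 8 | tert-butyldimethyl{[(1S,5R)-2,6,6-trimethyl-5-[(triethylsilyl)oxy]cyclohex-2-en-1-yl]methoxy}silane | CC1=CC[C@@H](O[Si](CC)(CC)CC)C(C)(C)[C@H]1CO[Si](C)(C)C(C)(C)C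
F7 | step 8 | (1R,5S)-5-(hydroxymethyl)-4,6,6-trimethylcyclohex-3-en-1-ol | CC1=CC[C@@H](O)C(C)(C)[C@H]1CO
F8 | step 8 | 7-{[(1S,5R)-5-hydroxy-2,6,6-trimethylcyclohex-2-en-1-yl]methoxy}-2H-chromen-2-one | CC1=CC[C@@H](O)C(C)(C)[C@H]1COc1ccc2ccc(=O)oc2c1
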